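## Analysis of the target

The target is a (3R)-isoflavanone, a 2,3-dihydro-4H-chromen-4-one. Ring A (C4a to C8a) carries a hydroxyl at C7. Ring C (O1, C2, C3, C4, C4a, C8a) carries ring B at C3. Ring B is a pentasubstituted benzene: C1' is bonded to C3, C2' and C3' bear free hydroxyls, C4' a methoxy group, C5' a 2-methylbut-3-en-2-yl (tertiary allyl) group, and only C6' a hydrogen. C3 is the only stereocentre. It is benzylic and alpha to the C4 ketone, so it is lost through the enol under base and more slowly under acid, and everything after its creation must stay close to neutral. The sensitive groups are the catechol (oxidation to the ortho-quinone), the terminal alkene (which rules out hydrogenolysis, strong acid and strong electrophiles) and three acidic phenols. The synthesis is hard for two reasons: the labile stereocentre has to be set late by a mild method, and ring B needs three contiguous oxygens, one specific terminal oxygen methylated, with a quaternary benzylic carbon next to it. The strategy rests on C2, a lone methylene between O1 and C3. The O1–C2 unit can be traced back to a methoxy group ortho to the carbonyl on ring A, and C3, flanked by the C4 carbonyl and C1' of ring B, can be traced back to a carbene carbon.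

## Retrosynthetic reasoning

**15 to 14.** The last operation should only unmask the three phenols, because C3 of 15 epimerises through the enol. Cutting the three O–Si bonds leads to 14, with O7 as a triisopropylsilyl ether and the catechol as a di-tert-butylsilylene. Silicon on all three oxygens allows one removal by acidic fluoride, without base, hydrogen or strong acid, so C3, the alkene and the catechol are safe.

**14 to 13.** The C2–C3 bond of ring C is cut. C2 becomes the methyl of a methoxy group on C8a and C3 becomes a diazo carbon, which gives 13. This cut is preferred to O1–C2, C3–C1' or C4–C4a because it closes the ring and creates C3 in the same event, under neutral conditions, from a diaryl ketone that has no stereocentre to protect. The forward reaction must decompose the diazo group on a chiral dirhodium tetracarboxylate, insert the carbene into a methoxy C–H bond to close a six-membered ring, and do so on one face. On the ring B side, an oxygen substituent with a C–H bond on the atom attached to oxygen would invite a faster five-membered insertion. The catechol is therefore bridged by silicon, which puts no C–H bond in that position.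

**13 to 12.** Removing the diazo group gives deoxybenzoin 12. Its methylene lies between the ketone and ring B and is acidic enough for direct diazo transfer from a sulfonyl azide.

**12 to 11 and 8.** The bond between the alpha carbon and C1' is cut, giving methyl ketone 11 and aryl bromide 8. This is the most convergent cut, since each half already carries its full substitution pattern. The forward reaction is a palladium-catalysed enolate arylation. It has to run with a weak base, so O7 carries the bulky triisopropylsilyl group, because a silyl ether para to a carbonyl is otherwise easily lost.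

**8 to 7 to 6.** The O-methyl group and then the bromine are removed. Bromination is placed before methylation because the free hydroxyl of 6 is a strong para director and its ortho position is already occupied, so the bromine should enter only at the carbon that becomes C1'.

**6 to 4 (through 5), then to 2 and 3, then to 1.** The bond from C5' to the quaternary carbon is cut by an aromatic Claisen rearrangement. The allyl unit is inverted in this rearrangement, so the tertiary allyl group comes from the prenyl ether 4, made from phenol 2 and bromide 3. Only one ortho position of 4 carries hydrogen, so the site of C–C bond formation is fixed. Phenol 2 comes from 1 by bridging two neighbouring hydroxyls. The symmetry of 1 makes this unambiguous, and the same silylene is kept to the end.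

**11 to 10 to 9.** Ketone 11 comes from 9 by silylation of the non-chelated 4-hydroxyl, then methylation of the chelated 2-hydroxyl. That methyl carbon is the future C2.

## Alternatives that were turned down

**Alternative 1:** Ring B itself is disconnected at C3'–C4', C1'–C2' and C4'–C5'. The precursors are the unsaturated acid chloride A1, which already holds rings A and C with C3 and C4 set (C4 as a silyl ether), and the alkyne A2. In the forward step an amine base dehydrochlorinates A1 to a vinylketene. Cycloaddition with A2, four-electron ring opening of the cyclobutenone, six-electron closure and tautomerisation give phenol A3.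
- For: every substituent of ring B is placed by construction, so no aromatic substitution has to be regioselective. The tertiary allyl group is carried in as part of an aliphatic chain. C3 is configurationally safe because C4 is at the alcohol level.
- Against: A2 loses isobutene on warming, while the cascade needs heat. Vinylketenes from alpha-branched acid chlorides dimerise. A3 still needs methylation of the hindered 4'-hydroxyl, acid cleavage of two tert-butyl ethers and a methoxymethyl ether next to the alkene, desilylation and oxidation at C4. A1 needs its own asymmetric synthesis of a 3,4-disubstituted chroman plus chain assembly.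
- Comparison: it is stronger on regiochemical certainty in ring B and on the stability of C3 during the build-up. The chosen route offers instead a convergent sequence of roughly half the length, in which C3 is created catalytically in the ring-closing step and is followed only by fluoride deprotection.

**Alternative 2:** The O1–C8a bond is disconnected. The precursor is diol A4, whose two stereocentres come from an auxiliary-controlled aldol reaction and reduction. In the forward step a copper-catalysed intramolecular aryl ether coupling under carbonate base joins the primary hydroxyl to the brominated carbon and gives the trans-isoflavan-4-ol A5.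
- For: the absolute and relative configuration come from chemistry whose sense is predictable. C3 cannot enolise until C4 is oxidised. Only the primary hydroxyl can close a ring of reasonable size.
- Against: the aldol needs the fully substituted ring B arylacetic acid, which costs homologation steps beyond the ring B chemistry used here, and a stoichiometric auxiliary that must be attached and removed. After A5, C4 must be oxidised and three methoxymethyl ethers removed with acid on the finished, enolisable ketone that also carries the tertiary allyl group.
- Comparison: it is stronger in predictability of configuration and in using only established reaction types. The chosen route is shorter, uses a catalytic source of chirality, and ends without acid.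

**Alternative 3:** The C4–C4a bond is disconnected. The precursor is the aryl iodide A6, a Weinreb amide that already holds the C3 stereocentre. In the forward step, iodine–magnesium exchange with an isopropylmagnesium reagent gives an arylmagnesium species that adds to the amide. The chelated tetrahedral intermediate releases ketone A7 on work-up.
- For: ring C is closed directly at the ketone oxidation level, the chelate shields the product from enolisation until the quench, and no new method is needed.
- Against: A6 has an acidic alpha-aryl amide hydrogen and a beta-aryloxy leaving group. The basic magnesium reagent can therefore racemise it or eliminate phenoxide to an acrylamide. A6 must first be made in enantiopure form, and the ether-forming step on a beta-hydroxy carbonyl compound has the same elimination risk. The three methoxymethyl ethers again come off with acid at the end.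
- Comparison: it is stronger in that each step has close precedent. But the stereocentre must survive three hazardous stages. In the chosen route it meets only one mild deprotection after it is formed.

Key step: step 10

Remark on the chemistry: which enantiomer of the dirhodium catalyst leads to (3R)-14 cannot be derived with confidence for this new substrate. The route is written with Rh2(S-PTTL)4 and assumes that it, or otherwise its mirror image Rh2(R-PTTL)4 from (R)-tert-leucine, delivers the (3R) product.

## Route

Step 1
Reactants: 1 pyrogallol
Product: 2 2,2-di-tert-butyl-1,3,2-benzodioxasilol-4-ol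
Conditions: tBu2Si(OTf)2 (1.0 equiv, slow addition), 2,6-lutidine, DMF, −20 → 0 °C, argon
Reagents that add atoms: di-tert-butylsilyl bis(trifluoromethanesulfonate), CC(C)(C)[Si](OS(=O)(=O)C(F)(F)F)(OS(=O)(=O)C(F)(F)F)C(C)(C)C
Why: Cyclic silylene formation with a bifunctional silyl triflate: after the first Si–O bond forms, the neighbouring hydroxyl displaces the second triflate and closes the five-membered dioxasilole, while the meta pair cannot be bridged; both adjacent pairs of 1 are equivalent by symmetry, so one phenol with a terminal hydroxyl left free is expected.

Step 2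
Reactants: 2 2,2-di-tert-butyl-1,3,2-benzodioxasilol-4-ol; 3 prenyl bromide
Product: 4 2,2-di-tert-butyl-4-[(3-methylbut-2-en-1-yl)oxy]-1,3,2-benzodioxasilole
Conditions: K2CO3, acetone, rt
Reagents that add atoms: none
Why: Williamson ether synthesis; the phenoxide displaces the primary allylic bromide at oxygen, and the hindered di-tert-butylsilylene should not be attacked by carbonate under anhydrous conditions.

Step 3
Reactants: 4 2,2-di-tert-butyl-4-[(3-methylbut-2-en-1-yl)oxy]-1,3,2-benzodioxasilole
Product: 6 2,2-di-tert-butyl-5-(2-methylbut-3-en-2-yl)-1,3,2-benzodioxasilol-4-ol, via ortho-dienone 5 (not isolated)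
Conditions: PhNEt2, 190 °C, sealed tube, argon
Reagents that add atoms: none
Why: Aromatic Claisen rearrangement, a [3,3]-sigmatropic shift that inverts the allyl unit, so the prenyl ether delivers the 2-methylbut-3-en-2-yl group to carbon; C5 is the only ortho position bearing hydrogen, and the amine solvent speeds tautomerisation of dienone 5 to phenol 6 before it can rearrange further.

Step 4
Reactants: 6 2,2-di-tert-butyl-5-(2-methylbut-3-en-2-yl)-1,3,2-benzodioxasilol-4-ol
Product: 7 7-bromo-2,2-di-tert-butyl-5-(2-methylbut-3-en-2-yl)-1,3,2-benzodioxasilol-4-ol
Conditions: N-bromosuccinimide (1.0 equiv), MeCN, −20 °C, dark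
Reagents that add atoms: N-bromosuccinimide, O=C1CCC(=O)N1Br
Why: Electrophilic aromatic bromination directed para by the free, coplanar hydroxyl; the ortho position is occupied, C6 is shielded by the quaternary carbon, and the hindered vinyl group without allylic hydrogens should react far more slowly than the trioxygenated ring.

Step 5
Reactants: 7 7-bromo-2,2-di-tert-butyl-5-(2-methylbut-3-en-2-yl)-1,3,2-benzodioxasilol-4-ol
Product: 8 7-bromo-2,2-di-tert-butyl-4-methoxy-5-(2-methylbut-3-en-2-yl)-1,3,2-benzodioxasilole
Conditions: MeI, K2CO3, acetone, 40 °C
Reagents that add atoms: iodomethane, CI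
Why: Williamson O-methylation of the hindered phenoxide with a small electrophile; silicon cannot reach the new phenoxide oxygen while still bound to the far oxygen, so silylene migration is not expected and the methyl group ends up on the oxygen next to the tertiary allyl group.

Step 6
Reactants: 9 2,4-dihydroxyacetophenone
Product: 10 1-[2-hydroxy-4-(triisopropylsilyloxy)phenyl]ethan-1-one
Conditions: iPr3SiCl (1.05 equiv), imidazole, CH2Cl2, 0 °C → rt
Reagents that add atoms: chlorotriisopropylsilane, CC(C)[Si](Cl)(C(C)C)C(C)C
Why: Selective phenol silylation; the 2-hydroxyl is hydrogen-bonded to the acetyl group and flanked by it, so the bulky chlorosilane reacts at the 4-hydroxyl; triisopropylsilyl is chosen because a silyl ether para to a carbonyl must later survive phosphate and amidine bases.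

Step 7
Reactants: 10 1-[2-hydroxy-4-(triisopropylsilyloxy)phenyl]ethan-1-one
Product: 11 1-[2-methoxy-4-(triisopropylsilyloxy)phenyl]ethan-1-one
Conditions: MeOH, PPh3, DIAD, THF, 0 °C → rt
Reagents that add atoms: methanol, CO
Why: Mitsunobu etherification; the chelated phenol is acidic enough to protonate the betaine and is methylated under neutral conditions, which avoids carbonate bases that could strip the silyl ether; this methyl carbon is the future C2.

Step 8
Reactants: 11 1-[2-methoxy-4-(triisopropylsilyloxy)phenyl]ethan-1-one; 8 7-bromo-2,2-di-tert-butyl-4-methoxy-5-(2-methylbut-3-en-2-yl)-1,3,2-benzodioxasilole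
Product: 12 2-[2,2-di-tert-butyl-7-methoxy-6-(2-methylbut-3-en-2-yl)-1,3,2-benzodioxasilol-4-yl]-1-[2-methoxy-4-(triisopropylsilyloxy)phenyl]ethan-1-one
Conditions: Pd2(dba)3 (2 mol%), Xantphos, K3PO4, toluene, 90 °C, argon
Reagents that add atoms: none
Why: Palladium-catalysed alpha-arylation of a ketone enolate (oxidative addition of 8 to zerovalent palladium, enolate binding, reductive elimination); the wide-bite-angle bisphosphine favours reductive elimination and monoarylation, the ortho oxygen of 8 disfavours a second arylation, and K3PO4 replaces an alkoxide so that both silicon groups survive.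

Step 9
Reactants: 12 2-[2,2-di-tert-butyl-7-methoxy-6-(2-methylbut-3-en-2-yl)-1,3,2-benzodioxasilol-4-yl]-1-[2-methoxy-4-(triisopropylsilyloxy)phenyl]ethan-1-one
Product: 13 2-diazo-2-[2,2-di-tert-butyl-7-methoxy-6-(2-methylbut-3-en-2-yl)-1,3,2-benzodioxasilol-4-yl]-1-[2-methoxy-4-(triisopropylsilyloxy)phenyl]ethan-1-one
Conditions: p-ABSA, DBU, MeCN, 0 °C → rt, dark
Reagents that add atoms: 4-acetamidobenzenesulfonyl azide, CC(=O)Nc1ccc(cc1)S(=O)(=O)N=[N+]=[N-]
Why: Regitz diazo transfer; the methylene of 12 is activated by both the ketone and ring B, so DBU forms the enolate directly and the sulfonyl azide transfers the diazo group without a prior activating acyl group.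

Step 10
Reactants: 13 2-diazo-2-[2,2-di-tert-butyl-7-methoxy-6-(2-methylbut-3-en-2-yl)-1,3,2-benzodioxasilol-4-yl]-1-[2-methoxy-4-(triisopropylsilyloxy)phenyl]ethan-1-one
Product: 14 (3R)-3-[2,2-di-tert-butyl-7-methoxy-6-(2-methylbut-3-en-2-yl)-1,3,2-benzodioxasilol-4-yl]-7-(triisopropylsilyloxy)-2,3-dihydro-4H-chromen-4-one
Conditions: Rh2(S-PTTL)4 (dirhodium tetrakis[N-phthaloyl-(S)-tert-leucinate], 1 mol%), toluene, 0 °C → rt, slow addition of 13 at high dilution, 4 Å molecular sieves, argon
Reagents that add atoms: none
Why: Proposed new method: the dirhodium tetracarboxylate expels dinitrogen from 13 and gives a rhodium-bound carbene at the future C3, tempered by ring B as donor and the aryl ketone as acceptor, which inserts through a concerted, asynchronous three-centre transition state with hydride-like transfer into a C–H bond of the ring A methoxy group and so forms C2–C3. The closest known reaction types are chroman-4-one formation by insertion of 2-alkoxyphenyl diazomethyl ketone carbenes into the O–CH2R group under chiral dirhodium carboxylates, intramolecular insertion of aryl diazoacetate carbenes into aryl methyl ethers, and enantioselective intermolecular insertion of donor/acceptor carbenes into methyl ethers; an aryl/acyl carbene closing a six-membered ring onto a methoxy group has not been shown. Ring C is closed as a six-membered ring by 1,6-C–H insertion (carbene carbon, C4, C4a, C8a, O1, methyl carbon). The only new stereocentre, C3, is the former carbene carbon, and its configuration is fixed by the face of the carbene that the C–H bond approaches, which the phthalimide wall of the tert-leucinate ligands dictates (catalyst control, no substrate stereocentre). The step needs C–H insertion to win over oxonium ylide formation at the methoxy oxygen with 1,2-methyl shift, over insertion on the ring B side, and over bimolecular reaction with the vinyl group: methyl migrates poorly and ylide formation is reversible, the silylene leaves no C–H bond within reach of a five- or six-membered transition state on ring B, and slow addition at high dilution suppresses cyclopropanation and carbene dimerisation. The ketone stereocentre arises under neutral, aprotic conditions and is not exposed to enolisation.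

Step 11
Reactants: 14 (3R)-3-[2,2-di-tert-butyl-7-methoxy-6-(2-methylbut-3-en-2-yl)-1,3,2-benzodioxasilol-4-yl]-7-(triisopropylsilyloxy)-2,3-dihydro-4H-chromen-4-one
Product: 15 (3R)-3-[2,3-dihydroxy-4-methoxy-5-(2-methylbut-3-en-2-yl)phenyl]-7-hydroxy-2,3-dihydro-4H-chromen-4-one
Conditions: HF·pyridine, pyridine, THF, 0 °C → rt, argon
Reagents that add atoms: none
Why: Fluoride-induced cleavage of the aryl silyl ether and of the cyclic silylene in one operation, driven by the strong Si–F bond; the medium is weakly acidic, so no enolate should form at C3 and the (3R) configuration should be kept, and neither the alkene nor the catechol reacts under argon.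

## Compound list

1 | pyrogallol (benzene-1,2,3-triol) | Oc1cccc(O)c1O | starting material
2 | 2,2-di-tert-butyl-1,3,2-benzodioxasilol-4-ol | Oc1cccc2O[Si](C(C)(C)C)(C(C)(C)C)Oc12 | intermediate
3 | prenyl bromide (1-bromo-3-methylbut-2-ene) | CC(C)=CCBr | starting material
4 | 2,2-di-tert-butyl-4-[(3-methylbut-2-en-1-yl)oxy]-1,3,2-benzodioxasilole | CC(C)=CCOc1cccc2O[Si](C(C)(C)C)(C(C)(C)C)Oc12 | intermediate
5 | 2,2-di-tert-butyl-5-(2-methylbut-3-en-2-yl)-1,3,2-benzodioxasilol-4(5H)-one (ortho-dienone, C5 configuration undefined) | C=CC(C)(C)C1C=CC2=C(O[Si](C(C)(C)C)(C(C)(C)C)O2)C1=O | intermediate (not isolated)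
6 | 2,2-di-tert-butyl-5-(2-methylbut-3-en-2-yl)-1,3,2-benzodioxasilol-4-ol | C=CC(C)(C)c1ccc2O[Si](C(C)(C)C)(C(C)(C)C)Oc2c1O | intermediate
7 | 7-bromo-2,2-di-tert-butyl-5-(2-methylbut-3-en-2-yl)-1,3,2-benzodioxasilol-4-ol | C=CC(C)(C)c1cc(Br)c2O[Si](C(C)(C)C)(C(C)(C)C)Oc2c1O | intermediate
8 | 7-bromo-2,2-di-tert-butyl-4-methoxy-5-(2-methylbut-3-en-2-yl)-1,3,2-benzodioxasilole | C=CC(C)(C)c1cc(Br)c2O[Si](C(C)(C)C)(C(C)(C)C)Oc2c1OC | intermediate
9 | 2,4-dihydroxyacetophenone | CC(=O)c1ccc(O)cc1O | starting material
10 | 1-[2-hydroxy-4-(triisopropylsilyloxy)phenyl]ethan-1-one | CC(=O)c1ccc(O[Si](C(C)C)(C(C)C)C(C)C)cc1O | intermediate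
11 | 1-[2-methoxy-4-(triisopropylsilyloxy)phenyl]ethan-1-one | CC(=O)c1ccc(O[Si](C(C)C)(C(C)C)C(C)C)cc1OC | intermediate
12 | 2-[2,2-di-tert-butyl-7-methoxy-6-(2-methylbut-3-en-2-yl)-1,3,2-benzodioxasilol-4-yl]-1-[2-methoxy-4-(triisopropylsilyloxy)phenyl]ethan-1-one | COc1cc(O[Si](C(C)C)(C(C)C)C(C)C)ccc1C(=O)Cc1cc(C(C)(C)C=C)c(OC)c2O[Si](C(C)(C)C)(C(C)(C)C)Oc12 | intermediate
13 | 2-diazo-2-[2,2-di-tert-butyl-7-methoxy-6-(2-methylbut-3-en-2-yl)-1,3,2-benzodioxasilol-4-yl]-1-[2-methoxy-4-(triisopropylsilyloxy)phenyl]ethan-1-one | COc1cc(O[Si](C(C)C)(C(C)C)C(C)C)ccc1C(=O)C(=[N+]=[N-])c1cc(C(C)(C)C=C)c(OC)c2O[Si](C(C)(C)C)(C(C)(C)C)Oc12 | intermediate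
14 | (3R)-3-[2,2-di-tert-butyl-7-methoxy-6-(2-methylbut-3-en-2-yl)-1,3,2-benzodioxasilol-4-yl]-7-(triisopropylsilyloxy)-2,3-dihydro-4H-chromen-4-one | C=CC(C)(C)c1cc([C@@H]2COc3cc(O[Si](C(C)C)(C(C)C)C(C)C)ccc3C2=O)c2O[Si](C(C)(C)C)(C(C)(C)C)Oc2c1OC | intermediate
15 | (3R)-3-[2,3-dihydroxy-4-methoxy-5-(2-methylbut-3-en-2-yl)phenyl]-7-hydroxy-2,3-dihydro-4H-chromen-4-one | C=CC(C)(C)c1cc([C@@H]2COc3cc(O)ccc3C2=O)c(O)c(O)c1OC | target

## Step count and least certain steps

Total step count: 11. Longest linear sequence: 9 steps (steps 1 to 5 and 8 to 11); steps 6 and 7 form the ring A branch.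

**Step 10 (key step).**
- What may go wrong: the carbene may attack the methoxy oxygen and form a five-membered oxonium ylide that collapses by 1,2-methyl shift, which contracts the ring.
- Enantioselectivity may be poor, because the only stereocentre is the carbene carbon and a stepwise hydride transfer followed by closure of a zwitterion would escape the catalyst.
- The carbene may be consumed bimolecularly by the vinyl group or by a second molecule of 13.
- Dinitrogen loss may be slow, because the diazo carbon is crowded by two ortho-substituted rings.
- Fallback: this uses known reactions only, sets out from 10 and 8 and returns at 14.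
  - Heating 10 with N,N-dimethylformamide dimethyl acetal should give the enaminone F1, and iodine should close it to 3-iodo-7-(triisopropylsilyloxy)chromen-4-one F2.
  - Bromide 8 is borylated with bis(pinacolato)diboron, PdCl2(dppf) and KOAc to the boronate F3.
  - Suzuki–Miyaura coupling of F2 and F3 (Pd(PPh3)4, K3PO4, dioxane) gives the isoflavone F4.
  - Asymmetric transfer hydrogenation with RuCl[(R,R)-TsDPEN](p-cymene) and HCO2H/Et3N reduces the C2–C3 double bond and then the ketone under dynamic kinetic resolution to the cis-(3R,4R)-isoflavan-4-ol F5. The (R,R) ligand is the choice expected from the behaviour of aryl alkyl ketones.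
  - Dess–Martin oxidation in pyridine-buffered CH2Cl2 restores the ketone without touching C3 and arrives at 14.

**Step 8.**
- What may go wrong: oxidative addition and reductive elimination may be slow with the hindered, electron-rich, ortho-oxygenated bromide. Silyl groups may be lost by attack of enolate or phosphate at silicon, especially at the silyl ether para to the carbonyl.
- Fallback: this sets out from 11 and 8 and returns at 13, bypassing 12 and step 9.
  - Ketone 11 is trifluoroacetylated (LiHMDS, CF3CO2CH2CF3, THF, −78 °C) to the 1,3-diketone F6.
  - Detrifluoroacetylative diazo transfer (MsN3, Et3N, MeCN, water) gives the diazomethyl ketone F7.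
  - Bromide 8 is converted by copper-catalysed halogen exchange (CuI, NaI, trans-N,N'-dimethylcyclohexane-1,2-diamine, dioxane, 110 °C) into the iodide F8.
  - Pd(PPh3)4, Ag2CO3 and Et3N in toluene at room temperature then couple F8 with the C–H bond of F7 with retention of the diazo group and give 13 directly.

**Step 4.**
- What may go wrong: the neighbouring phenol may capture a bromonium ion formed at the vinyl group (bromoetherification). The very electron-rich phenol may be over-brominated or oxidised.
- Fallback: this sets out from 6 and returns at 8. Phenol 6 is methylated first (MeI, K2CO3, acetone) to the methyl ether F9. The ring is then brominated with N-bromosuccinimide in MeCN at 0 °C, where no hydroxyl can trap a bromonium ion. Regiocontrol then rests on the ortho ring oxygen, the para methoxy group and the shielding of the other free position by the quaternary carbon.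

**Step 3.**
- What may go wrong: the ortho product may be diverted by the abnormal Claisen pathway, in which the phenolic O–H adds to the vinyl group and the side chain isomerises. Dienone 5 may undergo an onward Cope shift to the para position. The prenyl group may be lost thermally.
- Fallback: this sets out from 4 and returns at 6. The rearrangement is run in PhNEt2 with acetic anhydride and NaOAc at 190 °C, so that the phenol is acetylated as it forms and the O–H needed for the abnormal pathway never exists. This should give the aryl acetate F10. DIBAL-H in CH2Cl2 at −78 °C then cleaves the acetate reductively and gives 6.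

## Further compounds

F1 | step 10 | (E)-3-(dimethylamino)-1-[2-hydroxy-4-(triisopropylsilyloxy)phenyl]prop-2-en-1-one | CN(C)/C=C/C(=O)c1ccc(O[Si](C(C)C)(C(C)C)C(C)C)cc1O
F2 | step 10 | 3-iodo-7-(triisopropylsilyloxy)-4H-chromen-4-one | O=c1c(I)coc2cc(O[Si](C(C)C)(C(C)C)C(C)C)ccc12
F3 | step 10 | 2,2-di-tert-butyl-4-methoxy-5-(2-methylbut-3-en-2-yl)-7-(4,4,5,5-tetramethyl-1,3,2-dioxaborolan-2-yl)-1,3,2-benzodioxasilole | C=CC(C)(C)c1cc(B2OC(C)(C)C(C)(C)O2)c2O[Si](C(C)(C)C)(C(C)(C)C)Oc2c1OC
F4 | step 10 | 3-[2,2-di-tert-butyl-7-methoxy-6-(2-methylbut-3-en-2-yl)-1,3,2-benzodioxasilol-4-yl]-7-(triisopropylsilyloxy)-4H-chromen-4-one | C=CC(C)(C)c1cc(-c2coc3cc(O[Si](C(C)C)(C(C)C)C(C)C)ccc3c2=O)c2O[Si](C(C)(C)C)(C(C)(C)C)Oc2c1OC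
F5 | step 10 | (3R,4R)-3-[2,2-di-tert-butyl-7-methoxy-6-(2-methylbut-3-en-2-yl)-1,3,2-benzodioxasilol-4-yl]-7-(triisopropylsilyloxy)chroman-4-ol (cis) | C=CC(C)(C)c1cc([C@@H]2COc3cc(O[Si](C(C)C)(C(C)C)C(C)C)ccc3[C@@H]2O)c2O[Si](C(C)(C)C)(C(C)(C)C)Oc2c1OC
F6 | step 8 | 4,4,4-trifluoro-1-[2-methoxy-4-(triisopropylsilyloxy)phenyl]butane-1,3-dione | COc1cc(O[Si](C(C)C)(C(C)C)C(C)C)ccc1C(=O)CC(=O)C(F)(F)F
F7 | step 8 | 2-diazo-1-[2-methoxy-4-(triisopropylsilyloxy)phenyl]ethan-1-one | COc1cc(O[Si](C(C)C)(C(C)C)C(C)C)ccc1C(=O)C=[N+]=[N-]
F8 | step 8 | 2,2-di-tert-butyl-7-iodo-4-methoxy-5-(2-methylbut-3-en-2-yl)-1,3,2-benzodioxasilole | C=CC(C)(C)c1cc(I)c2O[Si](C(C)(C)C)(C(C)(C)C)Oc2c1OC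
F9 | step 4 | 2,2-di-tert-butyl-4-methoxy-5-(2-methylbut-3-en-2-yl)-1,3,2-benzodioxasilole | C=CC(C)(C)c1ccc2O[Si](C(C)(C)C)(C(C)(C)C)Oc2c1OC
F10 | step 3 | 2,2-di-tert-butyl-5-(2-methylbut-3-en-2-yl)-1,3,2-benzodioxasilol-4-yl acetate | C=CC(C)(C)c1ccc2O[Si](C(C)(C)C)(C(C)(C)C)Oc2c1OC(C)=O
A1 | alternative 1 | 2-[(3R,4R)-4-(tert-butyldimethylsilyloxy)-7-(methoxymethoxy)chroman-3-yl]-5,5-dimethylhepta-2,6-dienoyl chloride | C=CC(C)(C)CC=C(C(Cl)=O)[C@@H]1COc2cc(OCOC)ccc2[C@@H]1O[Si](C)(C)C(C)(C)C
A2 | alternative 1 | di-tert-butoxyethyne | CC(C)(C)OC#COC(C)(C)C
A3 | alternative 1 | (3R,4R)-cis-isoflavan-4-ol tert-butyldimethylsilyl ether with 7-O-methoxymethyl, 2',3'-di-O-tert-butyl and free 4'-hydroxyl | C=CC(C)(C)c1cc([C@@H]2COc3cc(OCOC)ccc3[C@@H]2O[Si](C)(C)C(C)(C)C)c(OC(C)(C)C)c(OC(C)(C)C)c1O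
A4 | alternative 2 | (1S,2R)-1-[2-bromo-4-(methoxymethoxy)phenyl]-2-[4-methoxy-2,3-bis(methoxymethoxy)-5-(2-methylbut-3-en-2-yl)phenyl]propane-1,3-diol | C=CC(C)(C)c1cc([C@H](CO)[C@H](O)c2ccc(OCOC)cc2Br)c(OCOC)c(OCOC)c1OC
A5 | alternative 2 | (3R,4S)-trans-isoflavan-4-ol, tris(methoxymethyl) protected | C=CC(C)(C)c1cc([C@@H]2COc3cc(OCOC)ccc3[C@H]2O)c(OCOC)c(OCOC)c1OC
A6 | alternative 3 | (2R)-3-[2-iodo-5-(methoxymethoxy)phenoxy]-N-methoxy-2-[4-methoxy-2,3-bis(methoxymethoxy)-5-(2-methylbut-3-en-2-yl)phenyl]-N-methylpropanamide | C=CC(C)(C)c1cc([C@H](COc2cc(OCOC)ccc2I)C(=O)N(C)OC)c(OCOC)c(OCOC)c1OC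
A7 | alternative 3 | (3R)-isoflavanone, tris(methoxymethyl) protected | C=CC(C)(C)c1cc([C@@H]2COc3cc(OCOC)ccc3C2=O)c(OCOC)c(OCOC)c1OC
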